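Remark on the chemistry: carotenoid locants (ring C1 to C6, chain C7 to C15, primes for the second half) are used for every intermediate, also where the systematic name numbers the ring differently.

## Structural features

The target is the C2-symmetric C40 carotenoid (3S,5R,8R,3′S,5′R,8′R)-auroxanthin: two identical bicyclic end groups joined through C8 and C8′ by an all-E heptaene (C9 to C9′) that carries four methyl branches. Each end group is a cyclohexane (ring A: C1 gem-dimethyl, C3 secondary carbinol, C5 quaternary) fused along C5–C6 to a 2,5-dihydrofuran (ring B: O, C5, C6=C7, C8). The stereocentres of each half are C3, C5 and C8; C5 and C8 flank the ring oxygen, C3 and C5 are 1,3-related across C4, and the C5 ether oxygen is trans to the C3 hydroxyl. The C8–O bond is allylic on both sides (C6=C7 and the polyene), so any acid able to ionise it scrambles C8; the polyene is also sensitive to light, oxygen and heat. The real difficulty is therefore ring B and not the chain: a fully substituted ether carbon (C5) that no SN2 reaction can make, next to the tetrasubstituted carbon C6 of a ring alkene, and a C8 centre that must be set under kinetic control and then kept away from acid. The key step uses the C5–C6 bond of ring A: an oxirane across it, on the face of the C3 hydroxyl, is opened at C5 by the C8 hydroxyl to form the O–C5 bond and ring B. The hydroxyl left on C6, between the hydrogen-free C1 and C5, can later be lost only toward C7.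

## Logic of the disconnections

25 ⇒ 24. Only the O–Si bonds at C3 and C3′ are cut. The hydroxyls travel as silyl ethers through the organometallic end game and are freed last, with basic fluoride, because 25 does not tolerate acid at C8. The forward step must leave ten alkenes and six stereocentres alone.

24 ⇒ 2 × 19 + 21. The C10–C11 and C10′–C11′ bonds and the two C9–CH3 bonds are cut. The cut follows the symmetry axis, so one chiral fragment is used twice, and the polyene exists for two steps only. The gain is C40 to C13 + C12 + two C1 units. The demand is syn addition of methyl and metal with methyl at C9 only, coupling with retention at both ends, and Lewis acids that do not ionise the C8–O bond.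

21 ⇒ 20. The C11=C12 and C11′=C12′ double bonds are cut back to formyl groups. 20 is commercial and already holds the three inner E-alkenes. The demand is an E-selective iodo-olefination carried out twice on an enal.

19 ⇒ 18 ⇒ 16 (via 17). The alkyne C–Si bond is restored, then the C6=C7 double bond is retraced to a tertiary hydroxyl on C6 and a methylene at C7. The C6 hydroxyl is exactly what the ring-forming step leaves behind, and since C1 and C5 carry no hydrogen it can leave in one direction only. The demand is an elimination that avoids a free C6 cation (a methyl shift from C1 would follow) and avoids acid.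

16 ⇒ 15. The O–Si bond at C3 is cut. The silyl ether is needed so that only the tertiary hydroxyl meets the dehydrating agent. The demand is discrimination between a secondary and a tertiary hydroxyl.

15 ⇒ 14. The O–C5 bond of ring B is cut and C5–C6 is closed as an oxirane. This replaces a quaternary ether carbon by an alkene-derived oxirane and leaves an acyclic carbinol at C8. The gain is one ring and the hardest stereocentre. The demand is opening at C5 with inversion, by the C8 hydroxyl only, without proton loss or 1,2-shift at C5.

14 ⇒ 13. The two oxirane C–O bonds are removed to give the C5=C6 alkene. The forward step must deliver oxygen to the face of the C3 hydroxyl, so that hydroxyl must be free at this stage.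

13 ⇒ 12 ⇒ 11. The C3 silyl ether is restored, then the C8–H bond is cut (carbinol to ketone). C8 is remote from C3, so it is set by a chiral catalyst on a ketone whose two flanks (alkynyl and CH2) differ strongly. The demand is high enantiofacial selectivity with no migration of the β,γ-double bond.

11 ⇒ 8 + 9 (via 10). The C8–C9 bond between the acyl carbon and the alkyne is cut. This gives a two-carbon alkyne building block that later becomes C9 and C10. The demand is a single addition to the acyl group.

8 ⇒ 7 ⇒ 4 + 5 (via 6). The amide C–N bond is exchanged for an ester C–O bond, then the C6–C7 sp2–sp3 bond is cut. The triflate fixes the double bond at C5=C6, which an aldol and dehydration at the ketone would not. 7 is an ethyl ester because it can be aminolysed directly, whereas a tert-butyl ester would need a separate acid cleavage. The demand is a coupling at an alkenyl carbon flanked by the substituents of C1 and C5.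

4 ⇒ 2 ⇒ 1 (via 3). The enol O–S bond, then the O–Si bond, are cut. 1 holds C3 in the right configuration and the gem-dimethyl group, and its only enolisable position is C5. The C5 stereocentre of 1 is given up on purpose.

## Other disconnections considered

Alternative 1: The cut is at C10–C11 and C10′–C11′ together with the two C9–CH3 bonds, so the target is seen as two molecules of the alkynyl dihydrofuran 19 and the pentaenyl diiodide 21. Forward, zirconium-catalysed methylalumination of 19 and palladium-catalysed coupling of the alkenyl metals with 21 would give the bis-silyl ether A1 in one flask.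
- In favour: four C–C bonds and two trisubstituted E-alkenes arise in one operation, the geometry follows from syn addition and retentive coupling and not from an equilibrium, and the symmetry is used fully.
- Against it as the strategic centre: it presupposes ring B with C5 and C8, the only hard part of the structure, and it exposes a doubly activated C8–O bond to AlMe3 and ZnCl2.
- Comparison: structurally the two plans do not compete, since A1 is identical with 24 and the chosen plan adopts this union unchanged as step 14. On fragment assembly and step economy the alternative is the equal of the chosen plan. Mechanistically the union is generic carbometalation and cross-coupling that would serve any C8 alkyne, whereas the stereochemical problem peculiar to this target is solved in step 9.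

Alternative 2: The cut removes the ring oxygen from between C5 and C8 of a butenolide, which is traced to the bicyclo[4.2.0]octenone A2 in which C5 and C8 are still joined by a C–C bond (C3 masked as a dioxolane). Forward, buffered m-CPBA would add to the strained C8 carbonyl and the fully substituted C5 would migrate to oxygen to give the butenolide A3 (Baeyer–Villiger ring expansion).
- In favour: migration is retentive, so the C5–O configuration is inherited from a C–C bond with no inversion and no cation; strain release helps; ring B appears with C6=C7 in place, so no hydroxyl has to be removed from C6. On these two points the alternative is better than the chosen plan.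
- Against it here: A2 needs its own enantioselective synthesis of an all-carbon quaternary centre. C3 is left at the ketone level and must later be reduced with the right facial sense. Above all, C8 arrives as a lactone carbonyl, so the chain has to be attached after partial reduction, through a planar allyl-stabilised oxocarbenium ion in which only the distant C5 substituents can bias the new centre.
- Comparison: on C5 the alternative is the safer (retention against an acid-triggered opening). On C8 and C3 the chosen plan is the safer (a reagent-controlled hydride transfer and a stereocentre bought with 1). On step economy the chosen plan is ahead, because deketalisation, ketone reduction, lactone reduction and C-alkynylation all lie between A3 and a compound of the type of 18.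

Alternative 3: The cut is at O–C8 and C6–C7, so ring B is assembled from the C5 tertiary ketol A4 (C6 ketone without enolisable hydrogen) and the silylated enynal A5. Forward, a diarylprolinol silyl ether with benzoic acid would activate A5 as its iminium ion, the tertiary hydroxyl of A4 would add to the β-carbon (C8), the enamine would close onto the C6 ketone and water would be lost, giving the formyl dihydrofuran A6.
- In favour: ring B, the C6=C7 bond and the C8 centre would be made in one catalytic operation with no epoxide, no cation and no dehydration step. A4 is two or three steps from 1, and after decarbonylation A6 would meet the chosen route at 18 in about half the number of steps. On step economy the alternative is clearly the better.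
- Against it here: a tertiary alcohol is a poor and reversible oxa-Michael donor, the acceptor ketone stands between two fully substituted carbons, the enynal offers a competing 1,6-position and can self-condense, and the extra formyl group on C7 has to be removed with a rhodium reagent in the presence of an alkyne.
- Comparison: C8 control is catalyst-based in both plans and thus comparable in principle, but here it rests on a reversible addition that can erode before the slow aldol step, whereas in the chosen plan C8 is fixed by an irreversible hydride transfer. Each event of the chosen plan is known on its substrate class, while the annulation onto a hindered non-enolisable ketone would be new ground. The chosen plan pays for this reliability with length.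

Key step: step 9

## Route

Step 1
Reactants: 1 actinol, (4R,6R)-4-hydroxy-2,2,6-trimethylcyclohexan-1-one
Product: 2 (4R,6R)-4-[(tert-butyldimethylsilyl)oxy]-2,2,6-trimethylcyclohexan-1-one
Conditions: TBSCl, imidazole, DMF, 25 °C
Reagents that add atoms: tert-butyldimethylsilyl chloride, CC(C)(C)[Si](C)(C)Cl
Why: Imidazole-promoted silyl ether formation at a secondary alcohol; the ketone and both stereocentres are untouched, and the ether shields the C3 oxygen from the strong base and triflating agent that follow.

Step 2
Reactants: 2 (4R,6R)-4-[(tert-butyldimethylsilyl)oxy]-2,2,6-trimethylcyclohexan-1-one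
Product: 4 (4R)-4-[(tert-butyldimethylsilyl)oxy]-2,6,6-trimethylcyclohex-1-en-1-yl trifluoromethanesulfonate, via potassium enolate 3 (not isolated)
Conditions: KN(SiMe3)2, THF, −78 °C; then PhNTf2, −78 → 0 °C
Reagents that add atoms: N-phenylbis(trifluoromethanesulfonimide), O=S(=O)(N(c1ccccc1)S(=O)(=O)C(F)(F)F)C(F)(F)F
Why: Enol triflate formation; only the C5 hydrogen is enolisable (C1 is quaternary), so a single tetrasubstituted enolate forms and is O-sulfonylated. The C5 stereocentre of 1 is erased on purpose, and the C3 silyloxy group is γ to the carbonyl and cannot be eliminated.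

Step 3
Reactants: 4 (4R)-4-[(tert-butyldimethylsilyl)oxy]-2,6,6-trimethylcyclohex-1-en-1-yl trifluoromethanesulfonate; 5 ethyl bromoacetate
Product: 7 ethyl 2-[(4R)-4-[(tert-butyldimethylsilyl)oxy]-2,6,6-trimethylcyclohex-1-en-1-yl]acetate, via Reformatsky reagent 6 (not isolated)
Conditions: 5, Zn dust (TMSCl-activated), THF, 40 °C; then 4, Pd2(dba)3 (2.5 mol %), XPhos (10 mol %), THF, 60 °C
Reagents that add atoms: none
Why: Negishi-type cross-coupling of an alkenyl triflate with a Reformatsky reagent (sp2–sp3), with a bulky biaryl phosphine to help the hindered oxidative addition and the reductive elimination. The triflate fixes the double bond at C5=C6, so the β,γ-unsaturated ester forms without touching C3.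

Step 4
Reactants: 7 ethyl 2-[(4R)-4-[(tert-butyldimethylsilyl)oxy]-2,6,6-trimethylcyclohex-1-en-1-yl]acetate
Product: 8 2-[(4R)-4-[(tert-butyldimethylsilyl)oxy]-2,6,6-trimethylcyclohex-1-en-1-yl]-N-methoxy-N-methylacetamide
Conditions: MeNH(OMe)·HCl, i-PrMgCl, THF, −20 → 0 °C
Reagents that add atoms: N,O-dimethylhydroxylamine hydrochloride, CNOC.Cl
Why: Weinreb amide formation by direct aminolysis of an ethyl ester with the chloromagnesium amide; at low temperature this weak, hindered base should not move the double bond into conjugation.

Step 5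
Reactants: 8 2-[(4R)-4-[(tert-butyldimethylsilyl)oxy]-2,6,6-trimethylcyclohex-1-en-1-yl]-N-methoxy-N-methylacetamide; 9 ethynyltrimethylsilane
Product: 11 1-[(4R)-4-[(tert-butyldimethylsilyl)oxy]-2,6,6-trimethylcyclohex-1-en-1-yl]-4-(trimethylsilyl)but-3-yn-2-one, via lithium acetylide 10 (not isolated)
Conditions: 9, n-BuLi, THF, −78 °C; then 8, −78 → 0 °C; aq NH4Cl
Reagents that add atoms: none
Why: Acylation of a lithium acetylide by a Weinreb amide; the chelated tetrahedral adduct survives until work-up, so a single addition gives the alkynyl ketone, and the silyl cap blocks conjugate addition at the alkyne terminus.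

Step 6
Reactants: 11 1-[(4R)-4-[(tert-butyldimethylsilyl)oxy]-2,6,6-trimethylcyclohex-1-en-1-yl]-4-(trimethylsilyl)but-3-yn-2-one
Product: 12 (2R)-1-[(4R)-4-[(tert-butyldimethylsilyl)oxy]-2,6,6-trimethylcyclohex-1-en-1-yl]-4-(trimethylsilyl)but-3-yn-2-ol (8R)
Conditions: RuCl(p-cymene)[(R,R)-TsDPEN] (2 mol %, converted to the amido complex with KOH beforehand), i-PrOH, 25 °C
Reagents that add atoms: none
Why: Noyori asymmetric transfer hydrogenation of an alkyl alkynyl ketone; the alkynyl group takes the place that an aryl group has in the six-membered hydride and proton transfer, so the (R,R)-catalyst should give the (8R)-carbinol independently of the remote C3 centre. The base-free medium spares the alkynylsilane and the β,γ-alkene.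

Step 7
Reactants: 12 (2R)-1-[(4R)-4-[(tert-butyldimethylsilyl)oxy]-2,6,6-trimethylcyclohex-1-en-1-yl]-4-(trimethylsilyl)but-3-yn-2-ol
Product: 13 (1R)-4-[(2R)-2-hydroxy-4-(trimethylsilyl)but-3-yn-1-yl]-3,5,5-trimethylcyclohex-3-en-1-ol
Conditions: CSA (0.2 equiv), MeOH, 25 °C
Reagents that add atoms: none
Why: Acid-catalysed methanolysis of a secondary silyl ether (O-desilylation); the alkynyl C–Si bond is stable to acid (fluoride or base would cleave it), and the tetrasubstituted alkene and the propargylic alcohol should not react with catalytic sulfonic acid in methanol.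

Step 8
Reactants: 13 (1R)-4-[(2R)-2-hydroxy-4-(trimethylsilyl)but-3-yn-1-yl]-3,5,5-trimethylcyclohex-3-en-1-ol
Product: 14 (1S,3S,6R)-6-[(2R)-2-hydroxy-4-(trimethylsilyl)but-3-yn-1-yl]-1,5,5-trimethyl-7-oxabicyclo[4.1.0]heptan-3-ol (oxirane cis to the ring hydroxyl; 3S,5S,6R,8R)
Conditions: VO(acac)2 (5 mol %), t-BuOOH (1.5 equiv, decane), CH2Cl2, 0 → 25 °C
Reagents that add atoms: tert-butyl hydroperoxide, CC(C)(C)OO
Why: Hydroxyl-directed epoxidation of a homoallylic alcohol through a vanadate alkyl peroxide: the ring C3 hydroxyl, bound to vanadium in its pseudoaxial conformer, delivers oxygen to its own face of C5=C6 and sets C5 (S) and C6 (R). The C8 carbinol is homoallylic as well; a chair-like model with the alkynyl group outward suggests that the (8R) configuration delivers to the same face, but this is not relied on.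

Step 9
Reactants: 14 (1S,3S,6R)-6-[(2R)-2-hydroxy-4-(trimethylsilyl)but-3-yn-1-yl]-1,5,5-trimethyl-7-oxabicyclo[4.1.0]heptan-3-ol
Product: 15 (2R,3aR,6S,7aR)-4,4,7a-trimethyl-2-[(trimethylsilyl)ethynyl]octahydro-1-benzofuran-3a,6-diol (cis ring fusion; 3S,5R,6R,8R)
Conditions: CSA (0.1 equiv), CH2Cl2, 0 °C
Reagents that add atoms: none
Why: The sulfonic acid protonates (or hydrogen-bonds to) the oxirane oxygen and the C5–O bond begins to lengthen, because C5 is the tertiary carbon that carries a methyl group, while C6 is wedged between C1 and C5 and could be reached by the C8 oxygen only through a four-membered ring. The C8 hydroxyl hangs from C6 through C7 on the face opposite to the oxirane oxygen, so it reaches C5 from the back, and proton loss completes the O–C5 bond. The closest known reaction type is the acid-catalysed cyclisation of 3,4-epoxy alcohols to 3-hydroxytetrahydrofurans by attack at the more substituted oxirane carbon. The ring closes in the 5-endo-tet mode with respect to the oxirane, which is feasible because the transition state is loose at C5 and the 4-exo alternative is strained. One stereocentre changes, C5, inverted from S to R; it is controlled by the oxirane configuration from step 8 and by the tether, which can deliver oxygen only anti to the oxirane oxygen, so the ether oxygen ends trans to the C3 hydroxyl and the ring fusion is cis, while C3, C6 and C8 are untouched. The step needs regioselectivity (C5 over C6), chemoselectivity against the C3 hydroxyl, and capture in preference to proton loss or a 1,2-shift at C5. The first is secured by ring size and substitution, the second by the C3 hydroxyl lying on the face of the oxirane oxygen where it cannot reach the back of either carbon, and the third by catalytic acid in a cold, non-nucleophilic solvent with the nucleophile already in place.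

Step 10
Reactants: 15 (2R,3aR,6S,7aR)-4,4,7a-trimethyl-2-[(trimethylsilyl)ethynyl]octahydro-1-benzofuran-3a,6-diol
Product: 16 (2R,3aR,6S,7aR)-6-[(tert-butyldimethylsilyl)oxy]-4,4,7a-trimethyl-2-[(trimethylsilyl)ethynyl]octahydro-1-benzofuran-3a-ol
Conditions: TBSCl, imidazole, DMF, 25 °C
Reagents that add atoms: tert-butyldimethylsilyl chloride, CC(C)(C)[Si](C)(C)Cl
Why: Silyl ether formation; the secondary C3 hydroxyl is silylated, while the tertiary C6 hydroxyl, flanked by two fully substituted carbons, stays free for the elimination.

Step 11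
Reactants: 16 (2R,3aR,6S,7aR)-6-[(tert-butyldimethylsilyl)oxy]-4,4,7a-trimethyl-2-[(trimethylsilyl)ethynyl]octahydro-1-benzofuran-3a-ol
Product: 18 tert-butyldimethyl{[(2R,6S,7aR)-4,4,7a-trimethyl-2-[(trimethylsilyl)ethynyl]-2,4,5,6,7,7a-hexahydro-1-benzofuran-6-yl]oxy}silane, via sulfamate ester 17 (not isolated)
Conditions: Burgess reagent, toluene, 50 °C
Reagents that add atoms: none
Why: Burgess dehydration (syn elimination through the sulfamate ester); C1 and C5 bear no hydrogen, so the only β-hydrogens are on C7 and the alkene can form only as C6=C7. The medium is non-acidic, which protects the C8–O bond that becomes doubly activated in the product.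

Step 12
Reactants: 18 tert-butyldimethyl{[(2R,6S,7aR)-4,4,7a-trimethyl-2-[(trimethylsilyl)ethynyl]-2,4,5,6,7,7a-hexahydro-1-benzofuran-6-yl]oxy}silane
Product: 19 tert-butyl{[(2R,6S,7aR)-2-ethynyl-4,4,7a-trimethyl-2,4,5,6,7,7a-hexahydro-1-benzofuran-6-yl]oxy}dimethylsilane
Conditions: K2CO3 (0.3 equiv), MeOH, 0 → 25 °C
Reagents that add atoms: none
Why: Protodesilylation of an alkynylsilane by catalytic methoxide; the silyl ether is stable, and the C8 hydrogen is far too weakly acidic for methoxide, so C8 is not at risk.

Step 13
Reactants: 20 (2E,4E,6E)-2,7-dimethylocta-2,4,6-trienedial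
Product: 21 (1E,3E,5E,7E,9E)-1,10-diiodo-3,8-dimethyldeca-1,3,5,7,9-pentaene
Conditions: CrCl2 (12 equiv), CHI3 (4 equiv), THF/1,4-dioxane, 0 → 25 °C, dark
Reagents that add atoms: iodoform, IC(I)I
Why: Takai olefination at both formyl groups with the geminal dichromium reagent formed from CHI3 and divalent chromium; elimination from the β-oxido chromium intermediate should give the E-iodoalkenes, and the existing trisubstituted alkenes keep their geometry.

Step 14
Reactants: 19 tert-butyl{[(2R,6S,7aR)-2-ethynyl-4,4,7a-trimethyl-2,4,5,6,7,7a-hexahydro-1-benzofuran-6-yl]oxy}dimethylsilane (two molecules); 21 (1E,3E,5E,7E,9E)-1,10-diiodo-3,8-dimethyldeca-1,3,5,7,9-pentaene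
Product: 24 bis(tert-butyldimethylsilyl) ether of (3S,5R,8R,3′S,5′R,8′R)-auroxanthin, via alkenylalane 22 (not isolated), via alkenylzinc chloride 23 (not isolated)
Conditions: 19 (2.3 equiv), AlMe3, Cp2ZrCl2 (25 mol %), CH2Cl2, 0 °C; then ZnCl2, THF, 21 (1.0 equiv), Pd(PPh3)4 (5 mol %), 25 °C, dark
Reagents that add atoms: trimethylaluminium, C[Al](C)C
Why: Zirconium-catalysed methylalumination (syn addition of CH3–Al with methyl at the internal carbon C9), then Negishi coupling of the alkenyl metal with both C–I bonds of 21 with retention; syn addition plus retention fixes the 9E and 9′E bonds. The C8 ether oxygen is γ to the metal and cannot be eliminated, and the short, cold exposure to AlMe3 is meant to spare the C8–O bond.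

Step 15
Reactants: 24 bis(tert-butyldimethylsilyl) ether of (3S,5R,8R,3′S,5′R,8′R)-auroxanthin
Product: 25 (3S,5R,8R,3′S,5′R,8′R)-auroxanthin
Conditions: TBAF, THF, 0 → 25 °C, dark
Reagents that add atoms: none
Why: Fluoride-mediated cleavage of both silyl ethers; basic conditions are chosen because the C8–O bond of the polyene ether ionises with acid, and no stereocentre or alkene is affected.

## Compound list

1 | actinol, (4R,6R)-4-hydroxy-2,2,6-trimethylcyclohexan-1-one | O=C1C(C)(C)C[C@H](O)C[C@H]1C | starting material
2 | (4R,6R)-4-[(tert-butyldimethylsilyl)oxy]-2,2,6-trimethylcyclohexan-1-one | O=C1C(C)(C)C[C@H](O[Si](C)(C)C(C)(C)C)C[C@H]1C | intermediate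
3 | potassium (4R)-4-[(tert-butyldimethylsilyl)oxy]-2,6,6-trimethylcyclohex-1-en-1-olate (not isolated) | [K+].[O-]C1=C(C)C[C@@H](O[Si](C)(C)C(C)(C)C)CC1(C)C | intermediate
4 | (4R)-4-[(tert-butyldimethylsilyl)oxy]-2,6,6-trimethylcyclohex-1-en-1-yl trifluoromethanesulfonate | FC(F)(F)S(=O)(=O)OC1=C(C)C[C@@H](O[Si](C)(C)C(C)(C)C)CC1(C)C | intermediate
5 | ethyl bromoacetate | CCOC(=O)CBr | starting material
6 | bromo(2-ethoxy-2-oxoethyl)zinc, Reformatsky reagent (not isolated) | CCOC(=O)C[Zn]Br | intermediate
7 | ethyl 2-[(4R)-4-[(tert-butyldimethylsilyl)oxy]-2,6,6-trimethylcyclohex-1-en-1-yl]acetate | CCOC(=O)CC1=C(C)C[C@@H](O[Si](C)(C)C(C)(C)C)CC1(C)C | intermediate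
8 | 2-[(4R)-4-[(tert-butyldimethylsilyl)oxy]-2,6,6-trimethylcyclohex-1-en-1-yl]-N-methoxy-N-methylacetamide | CON(C)C(=O)CC1=C(C)C[C@@H](O[Si](C)(C)C(C)(C)C)CC1(C)C | intermediate
9 | ethynyltrimethylsilane | C#C[Si](C)(C)C | starting material
10 | lithium (trimethylsilyl)acetylide (not isolated) | [Li]C#C[Si](C)(C)C | intermediate
11 | 1-[(4R)-4-[(tert-butyldimethylsilyl)oxy]-2,6,6-trimethylcyclohex-1-en-1-yl]-4-(trimethylsilyl)but-3-yn-2-one | C[Si](C)(C)C#CC(=O)CC1=C(C)C[C@@H](O[Si](C)(C)C(C)(C)C)CC1(C)C | intermediate
12 | (2R)-1-[(4R)-4-[(tert-butyldimethylsilyl)oxy]-2,6,6-trimethylcyclohex-1-en-1-yl]-4-(trimethylsilyl)but-3-yn-2-ol | C[Si](C)(C)C#C[C@H](O)CC1=C(C)C[C@@H](O[Si](C)(C)C(C)(C)C)CC1(C)C | intermediate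
13 | (1R)-4-[(2R)-2-hydroxy-4-(trimethylsilyl)but-3-yn-1-yl]-3,5,5-trimethylcyclohex-3-en-1-ol | C[Si](C)(C)C#C[C@H](O)CC1=C(C)C[C@@H](O)CC1(C)C | intermediate
14 | (1S,3S,6R)-6-[(2R)-2-hydroxy-4-(trimethylsilyl)but-3-yn-1-yl]-1,5,5-trimethyl-7-oxabicyclo[4.1.0]heptan-3-ol (oxirane cis to the ring hydroxyl) | C[Si](C)(C)C#C[C@H](O)C[C@]12O[C@@]1(C)C[C@@H](O)CC2(C)C | intermediate
15 | (2R,3aR,6S,7aR)-4,4,7a-trimethyl-2-[(trimethylsilyl)ethynyl]octahydro-1-benzofuran-3a,6-diol (cis-fused) | C[Si](C)(C)C#C[C@H]1C[C@@]2(O)C(C)(C)C[C@H](O)C[C@@]2(C)O1 | intermediate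
16 | (2R,3aR,6S,7aR)-6-[(tert-butyldimethylsilyl)oxy]-4,4,7a-trimethyl-2-[(trimethylsilyl)ethynyl]octahydro-1-benzofuran-3a-ol | C[Si](C)(C)C#C[C@H]1C[C@@]2(O)C(C)(C)C[C@H](O[Si](C)(C)C(C)(C)C)C[C@@]2(C)O1 | intermediate
17 | triethylammonium salt of the N-(methoxycarbonyl)sulfamate ester of 16 at the C6 oxygen (not isolated) | C[Si](C)(C)C#C[C@H]1C[C@@]2(OS(=O)(=O)[N-]C(=O)OC)C(C)(C)C[C@H](O[Si](C)(C)C(C)(C)C)C[C@@]2(C)O1.CC[NH+](CC)CC | intermediate
18 | tert-butyldimethyl{[(2R,6S,7aR)-4,4,7a-trimethyl-2-[(trimethylsilyl)ethynyl]-2,4,5,6,7,7a-hexahydro-1-benzofuran-6-yl]oxy}silane | C[Si](C)(C)C#C[C@H]1C=C2C(C)(C)C[C@H](O[Si](C)(C)C(C)(C)C)C[C@@]2(C)O1 | intermediate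
19 | tert-butyl{[(2R,6S,7aR)-2-ethynyl-4,4,7a-trimethyl-2,4,5,6,7,7a-hexahydro-1-benzofuran-6-yl]oxy}dimethylsilane | C#C[C@H]1C=C2C(C)(C)C[C@H](O[Si](C)(C)C(C)(C)C)C[C@@]2(C)O1 | intermediate
20 | (2E,4E,6E)-2,7-dimethylocta-2,4,6-trienedial | O=C/C(C)=C/C=C/C=C(C)/C=O | starting material
21 | (1E,3E,5E,7E,9E)-1,10-diiodo-3,8-dimethyldeca-1,3,5,7,9-pentaene | I/C=C/C(C)=C/C=C/C=C(C)/C=C/I | intermediate
22 | dimethyl[(1E)-2-{(2R,6S,7aR)-6-[(tert-butyldimethylsilyl)oxy]-4,4,7a-trimethyl-2,4,5,6,7,7a-hexahydro-1-benzofuran-2-yl}prop-1-en-1-yl]alumane (not isolated) | C[Al](C)/C=C(\C)[C@H]1C=C2C(C)(C)C[C@H](O[Si](C)(C)C(C)(C)C)C[C@@]2(C)O1 | intermediate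
23 | chloro[(1E)-2-{(2R,6S,7aR)-6-[(tert-butyldimethylsilyl)oxy]-4,4,7a-trimethyl-2,4,5,6,7,7a-hexahydro-1-benzofuran-2-yl}prop-1-en-1-yl]zinc (not isolated) | Cl[Zn]/C=C(\C)[C@H]1C=C2C(C)(C)C[C@H](O[Si](C)(C)C(C)(C)C)C[C@@]2(C)O1 | intermediate
24 | bis(tert-butyldimethylsilyl) ether of (3S,5R,8R,3′S,5′R,8′R)-auroxanthin | CC(/C=C/C=C(\C)[C@H]1C=C2C(C)(C)C[C@H](O[Si](C)(C)C(C)(C)C)C[C@@]2(C)O1)=C\C=C\C=C(C)\C=C\C=C(/C)[C@H]1C=C2C(C)(C)C[C@H](O[Si](C)(C)C(C)(C)C)C[C@@]2(C)O1 | intermediate
25 | (3S,5R,8R,3′S,5′R,8′R)-auroxanthin, all-E-5,8:5′,8′-diepoxy-5,8,5′,8′-tetrahydro-β,β-carotene-3,3′-diol | CC(/C=C/C=C(\C)[C@H]1C=C2C(C)(C)C[C@H](O)C[C@@]2(C)O1)=C\C=C\C=C(C)\C=C\C=C(/C)[C@H]1C=C2C(C)(C)C[C@H](O)C[C@@]2(C)O1 | target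

## Step count and least certain steps

Total: 15 steps. Longest linear sequence: 14 steps (steps 1 to 12, 14 and 15, from 1 to 25); step 13 is a one-step branch from 20.

Step 9 (key step). The most likely failure is ionisation at C5 running ahead of ring closure, so that proton loss from C4 or from the C5 methyl group (allylic alcohols) or a 1,2-shift to C5 (ring contraction or ketone formation) competes with capture by the weakly nucleophilic propargylic hydroxyl.

Step 14. The most likely failure is ionisation of the C8–O bond of 19, 22, 23 or 24 by the aluminium and zinc Lewis acids (an allyl and propargyl cation with a tertiary terminus at C6), with loss of configuration at C8; an incomplete second coupling is the lesser risk. The fallback carbometalates before ring B has its alkene and couples under basic conditions; it sets out from 16 and returns at 24. K2CO3 in MeOH would give the terminal alkyne F1. Cp2ZrCl2 and AlMe3, then I2, would give the (E)-iodoalkene F2; here the C8–O bond is only propargylic when it meets AlMe3 and the C6 hydroxyl travels as its aluminium alkoxide. Burgess dehydration would give the iodoalkenyl dihydrofuran F3. Separately, 20 with CrCl2, LiI and Cl2CHBpin would give the bis(pinacol boronate) F4. Two-fold Suzuki–Miyaura coupling of F3 with F4 (Pd(PPh3)4, aqueous K3PO4, THF) would give 24.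

Step 8. The most likely failure is erosion of facial selectivity because the C8 hydroxyl competes as a second homoallylic directing group, together with vanadium-mediated oxidation of the propargylic carbinol. The fallback leaves only the ring hydroxyl free; it sets out from 12 and returns at 14. Ac2O, pyridine and DMAP would give the C8 acetate F5. HF·pyridine in THF would free the C3 hydroxyl to give the hydroxy acetate F6. VO(acac)2 and t-BuOOH would then give the syn-epoxy acetate F7 with a single director, and i-Bu2AlH in CH2Cl2 at −78 °C would remove the acetyl group without touching the oxirane or the alkynylsilane, to give 14.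

Step 3. The most likely failure is slow oxidative addition and transmetalation at the tetrasubstituted triflate flanked by the C1 and C5 substituents, so that self-condensation of the zinc enolate and reduction of the triflate take over. The fallback uses an sp2 tin partner and passes through the aldehyde; it sets out from 4 and returns at 11. Stille coupling of 4 with tributyl[(Z)-2-ethoxyvinyl]stannane (Pd(PPh3)4, LiCl, CuI, DMF) would give the dienyl ether F8. Oxalic acid in wet THF would hydrolyse it to the aldehyde F9. Addition of 10 would give the propargylic alcohol F10 as a mixture at C8, and Dess–Martin periodinane would oxidise it to 11, so that C8 is still set by step 6.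

Step 13. The most likely failure is incomplete E-selectivity at one of the two new alkenes (enals are the less selective substrates) and light-induced isomerisation of the pentaenyl diiodide during isolation. The fallback makes the two iodoalkenes by syn hydrometalation of alkynes; it sets out from 20 and returns at 21. CBr4 and PPh3 would give the bis(dibromoalkene) F11, n-BuLi in THF at −78 °C would convert it to the dienediyne F12, and Cp2Zr(H)Cl followed by I2 would give 21 with both new alkenes E by mechanism.

## Further compounds

F1 | step 14 | (2R,3aR,6S,7aR)-6-[(tert-butyldimethylsilyl)oxy]-2-ethynyl-4,4,7a-trimethyloctahydro-1-benzofuran-3a-ol | C#C[C@H]1C[C@@]2(O)C(C)(C)C[C@H](O[Si](C)(C)C(C)(C)C)C[C@@]2(C)O1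
F2 | step 14 | (2R,3aR,6S,7aR)-6-[(tert-butyldimethylsilyl)oxy]-2-[(1E)-1-iodoprop-1-en-2-yl]-4,4,7a-trimethyloctahydro-1-benzofuran-3a-ol | I/C=C(\C)[C@H]1C[C@@]2(O)C(C)(C)C[C@H](O[Si](C)(C)C(C)(C)C)C[C@@]2(C)O1
F3 | step 14 | tert-butyl{[(2R,6S,7aR)-2-[(1E)-1-iodoprop-1-en-2-yl]-4,4,7a-trimethyl-2,4,5,6,7,7a-hexahydro-1-benzofuran-6-yl]oxy}dimethylsilane | I/C=C(\C)[C@H]1C=C2C(C)(C)C[C@H](O[Si](C)(C)C(C)(C)C)C[C@@]2(C)O1
F4 | step 14 | 2,2′-[(1E,3E,5E,7E,9E)-3,8-dimethyldeca-1,3,5,7,9-pentaene-1,10-diyl]bis(4,4,5,5-tetramethyl-1,3,2-dioxaborolane) | CC1(C)OB(/C=C/C(C)=C/C=C/C=C(C)/C=C/B2OC(C)(C)C(C)(C)O2)OC1(C)C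
F5 | step 8 | (2R)-1-[(4R)-4-[(tert-butyldimethylsilyl)oxy]-2,6,6-trimethylcyclohex-1-en-1-yl]-4-(trimethylsilyl)but-3-yn-2-yl acetate | C[Si](C)(C)C#C[C@H](OC(C)=O)CC1=C(C)C[C@@H](O[Si](C)(C)C(C)(C)C)CC1(C)C
F6 | step 8 | (2R)-1-[(4R)-4-hydroxy-2,6,6-trimethylcyclohex-1-en-1-yl]-4-(trimethylsilyl)but-3-yn-2-yl acetate | C[Si](C)(C)C#C[C@H](OC(C)=O)CC1=C(C)C[C@@H](O)CC1(C)C
F7 | step 8 | (2R)-1-[(1R,4S,6S)-4-hydroxy-2,2,6-trimethyl-7-oxabicyclo[4.1.0]heptan-1-yl]-4-(trimethylsilyl)but-3-yn-2-yl acetate (oxirane cis to the ring hydroxyl) | C[Si](C)(C)C#C[C@H](OC(C)=O)C[C@]12O[C@@]1(C)C[C@@H](O)CC2(C)C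
F8 | step 3 | tert-butyl{[(1R)-4-[(Z)-2-ethoxyethenyl]-3,5,5-trimethylcyclohex-3-en-1-yl]oxy}dimethylsilane | CCO/C=C\C1=C(C)C[C@@H](O[Si](C)(C)C(C)(C)C)CC1(C)C
F9 | step 3 | 2-[(4R)-4-[(tert-butyldimethylsilyl)oxy]-2,6,6-trimethylcyclohex-1-en-1-yl]acetaldehyde | O=CCC1=C(C)C[C@@H](O[Si](C)(C)C(C)(C)C)CC1(C)C
F10 | step 3 | (2RS)-1-[(4R)-4-[(tert-butyldimethylsilyl)oxy]-2,6,6-trimethylcyclohex-1-en-1-yl]-4-(trimethylsilyl)but-3-yn-2-ol (both C8 epimers) | C[Si](C)(C)C#CC(O)CC1=C(C)C[C@@H](O[Si](C)(C)C(C)(C)C)CC1(C)C
F11 | step 13 | (3E,5E,7E)-1,1,10,10-tetrabromo-3,8-dimethyldeca-1,3,5,7,9-pentaene | BrC(Br)=C/C(C)=C/C=C/C=C(C)/C=C(Br)Br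
F12 | step 13 | (3E,5E,7E)-3,8-dimethyldeca-3,5,7-triene-1,9-diyne | C#C/C(C)=C/C=C/C=C(C)/C#C
A1 | alternative 1 | bis(tert-butyldimethylsilyl) ether of (3S,5R,8R,3′S,5′R,8′R)-auroxanthin (identical with 24) | CC(/C=C/C=C(\C)[C@H]1C=C2C(C)(C)C[C@H](O[Si](C)(C)C(C)(C)C)C[C@@]2(C)O1)=C\C=C\C=C(C)\C=C\C=C(/C)[C@H]1C=C2C(C)(C)C[C@H](O[Si](C)(C)C(C)(C)C)C[C@@]2(C)O1
A2 | alternative 2 | (6R)-2,2,6-trimethylspiro[bicyclo[4.2.0]oct-1(8)-ene-4,2′-[1,3]dioxolan]-7-one (fused cyclobutenone; C5–C8 bond intact) | O=C1C=C2C(C)(C)CC3(OCCO3)C[C@]21C
A3 | alternative 2 | (7aR)-4,4,7a-trimethyl-4,5,7,7a-tetrahydro-2H-spiro[1-benzofuran-6,2′-[1,3]dioxolan]-2-one (3-oxololiolide ethylene ketal) | O=C1C=C2C(C)(C)CC3(OCCO3)C[C@@]2(C)O1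
A4 | alternative 3 | (2R,4S)-4-[(tert-butyldimethylsilyl)oxy]-2-hydroxy-2,6,6-trimethylcyclohexan-1-one | O=C1C(C)(C)C[C@H](O[Si](C)(C)C(C)(C)C)C[C@@]1(C)O
A5 | alternative 3 | (2E)-5-(trimethylsilyl)pent-2-en-4-ynal | C[Si](C)(C)C#C/C=C/C=O
A6 | alternative 3 | (2R,6S,7aR)-6-[(tert-butyldimethylsilyl)oxy]-4,4,7a-trimethyl-2-[(trimethylsilyl)ethynyl]-2,4,5,6,7,7a-hexahydro-1-benzofuran-3-carbaldehyde | C[Si](C)(C)C#C[C@H]1C(C=O)=C2C(C)(C)C[C@H](O[Si](C)(C)C(C)(C)C)C[C@@]2(C)O1
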